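**Retrosynthetic overview**
1. Target 20 ⇒ open the furan O1–C2 bond to give o-hydroxybenzyl aryl ketone 19, carried as its tetra-MOM ether 18. The furan is the only ring made and is closed last; rings A and B are bought.
2. 18 ⇒ β-keto ester 17 (Krapcho) ⇒ crossed Claisen condensation forming the C2–C3 bond from ring A arylacetate 13 (donor) and ring B benzoate 15 (acceptor).
3. 13 ⇒ 2-arylethanol 10 (oxidation, esterification) ⇒ geranyl–aryl bond by directed ortho-metalation between the two OMOM groups, using (E)-geranyl bromide 7.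
4. The C2 side chain comes from 4-bromoresorcinol 1 by Br/Li exchange and ethylene oxide 3; 15 comes from methyl 3,5-dihydroxybenzoate 14.

Assumption: the target has no stereocentre. Its only stereo-element is the E double bond of the geranyl chain, so "single enantiomer" is read as the single E isomer drawn.
Abbreviations: geranyl = (2E)-3,7-dimethylocta-2,6-dien-1-yl; MOM = CH2OCH3; TBS = SiMe2(t-Bu).

**Step 1**
Reactants: 1 4-bromoresorcinol (4-bromobenzene-1,3-diol)
Product: 2 1-bromo-2,4-bis(methoxymethoxy)benzene
Conditions: MOMCl (3 equiv), iPr2NEt (4 equiv), CH2Cl2, 0 °C → rt, 12 h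
Reagents that add atoms: chloromethyl methyl ether (MOMCl), COCCl
Why: Base-mediated O-alkylation (MOM acetal protection) of both phenols is a standard high-yielding reaction that leaves the aryl bromide alone, and the OMOM groups later withstand organolithiums and act as ortho-directing groups.

**Step 2**
Reactants: 2 1-bromo-2,4-bis(methoxymethoxy)benzene; 3 ethylene oxide (oxirane)
Product: 5 2-[2,4-bis(methoxymethoxy)phenyl]ethan-1-ol, via aryllithium 4 (not isolated)
Conditions: n-BuLi (1.1 equiv), THF, −78 °C, 30 min; 3 (3 equiv, THF solution), −78 °C → rt; H2O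
Reagents that add atoms: none
Why: Bromine–lithium exchange at −78 °C is far faster than any deprotonation and places the carbanion only at C1, and the aryllithium then opens the unhindered epoxide by SN2 attack to install the two-carbon side chain.

**Step 3**
Reactants: 5 2-[2,4-bis(methoxymethoxy)phenyl]ethan-1-ol
Product: 6 tert-butyl{2-[2,4-bis(methoxymethoxy)phenyl]ethoxy}dimethylsilane
Conditions: TBSCl (1.2 equiv), imidazole (2.5 equiv), DMF, rt, 3 h
Reagents that add atoms: tert-butyldimethylsilyl chloride (TBSCl), CC(C)(C)[Si](C)(C)Cl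
Why: Imidazole-promoted silylation of the primary alcohol masks the acidic OH, so the next organolithium step needs no extra base and cannot O-alkylate.

**Step 4**
Reactants: 6 tert-butyl{2-[2,4-bis(methoxymethoxy)phenyl]ethoxy}dimethylsilane; 7 geranyl bromide ((2E)-1-bromo-3,7-dimethylocta-2,6-diene)
Product: 9 tert-butyl{2-[3-geranyl-2,4-bis(methoxymethoxy)phenyl]ethoxy}dimethylsilane, via aryllithium 8 (not isolated)
Conditions: n-BuLi (1.3 equiv), THF, 0 °C → rt, 1.5 h; CuI (10 mol %), −40 °C; 7 (1.4 equiv), −40 °C → rt; H2O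
Reagents that add atoms: none
Why: Directed ortho-metalation takes place at the only C–H flanked by two coordinating OMOM groups, and copper-catalysed SN2 allylic substitution on primary bromide 7 joins the chain at its unsubstituted terminus with the E double bond of 7 carried over unchanged.

**Step 5**
Reactants: 9 tert-butyl{2-[3-geranyl-2,4-bis(methoxymethoxy)phenyl]ethoxy}dimethylsilane
Product: 10 2-[3-geranyl-2,4-bis(methoxymethoxy)phenyl]ethan-1-ol
Conditions: Bu4NF (1.5 equiv), THF, rt, 2 h
Reagents that add atoms: none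
Why: Fluoride-driven desilylation (formation of the strong Si–F bond) frees the primary alcohol under conditions that leave the MOM acetals and both alkenes untouched.

**Step 6**
Reactants: 10 2-[3-geranyl-2,4-bis(methoxymethoxy)phenyl]ethan-1-ol
Product: 12 [3-geranyl-2,4-bis(methoxymethoxy)phenyl]acetic acid, via arylacetaldehyde 11 (not isolated)
Conditions: TEMPO (20 mol %), PhI(OAc)2 (2.5 equiv), MeCN/H2O 1:1, rt, 5 h
Reagents that add atoms: water, O
Why: The TEMPO/PhI(OAc)2 oxoammonium oxidation takes the primary alcohol through the aldehyde hydrate to the acid without chlorine-based oxidants or strong acid, so the trisubstituted alkenes, the electron-rich ring and the MOM acetals survive.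

**Step 7**
Reactants: 12 [3-geranyl-2,4-bis(methoxymethoxy)phenyl]acetic acid
Product: 13 methyl [3-geranyl-2,4-bis(methoxymethoxy)phenyl]acetate
Conditions: MeI (1.5 equiv), K2CO3 (2 equiv), DMF, rt, 4 h
Reagents that add atoms: iodomethane (MeI), CI
Why: SN2 O-alkylation of the carboxylate gives the methyl ester without the acid that a Fischer esterification needs and that the MOM groups would not stand.

**Step 8**
Reactants: 14 methyl 3,5-dihydroxybenzoate
Product: 15 methyl 3,5-bis(methoxymethoxy)benzoate
Conditions: MOMCl (3 equiv), iPr2NEt (4 equiv), CH2Cl2, 0 °C → rt, 12 h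
Reagents that add atoms: chloromethyl methyl ether (MOMCl), COCCl
Why: The same base-mediated O-alkylation (MOM protection) removes the acidic phenol protons that would quench the enolate in the coupling, and it leaves the ester untouched.

**Step 9 (key fragment coupling)**
Reactants: 13 methyl [3-geranyl-2,4-bis(methoxymethoxy)phenyl]acetate; 15 methyl 3,5-bis(methoxymethoxy)benzoate
Product: 17 methyl 3-[3,5-bis(methoxymethoxy)phenyl]-2-[3-geranyl-2,4-bis(methoxymethoxy)phenyl]-3-oxopropanoate (racemic at C2), via lithium enolate 16 (not isolated)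
Conditions: LiN(SiMe3)2 (2.5 equiv), THF, −78 °C, 45 min; 15 (1.2 equiv), −78 °C → rt, 12 h; sat. aq NH4Cl
Reagents that add atoms: none
Why: In this crossed Claisen condensation the fully preformed enolate of 13 cannot self-condense, benzoate 15 has no α-hydrogen and can only be the acceptor, and excess LiN(SiMe3)2 deprotonates the β-keto ester as it forms and pulls the equilibrium over, while the new α-stereocentre is racemic, enolisable and deleted in step 10.

**Step 10**
Reactants: 17 methyl 3-[3,5-bis(methoxymethoxy)phenyl]-2-[3-geranyl-2,4-bis(methoxymethoxy)phenyl]-3-oxopropanoate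
Product: 18 1-[3,5-bis(methoxymethoxy)phenyl]-2-[3-geranyl-2,4-bis(methoxymethoxy)phenyl]ethan-1-one
Conditions: LiCl (5 equiv), H2O (5 equiv), DMSO, 130 °C, N2, 3 h
Reagents that add atoms: none
Why: In the Krapcho dealkoxycarbonylation chloride demethylates the activated ester by SN2 attack and the β-keto carboxylate loses CO2 under essentially neutral conditions that the MOM acetals and the geranyl chain tolerate, which also removes the racemic centre.

**Step 11**
Reactants: 18 1-[3,5-bis(methoxymethoxy)phenyl]-2-[3-geranyl-2,4-bis(methoxymethoxy)phenyl]ethan-1-one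
Product: 20 mulberrofuran L (5-[7-geranyl-6-hydroxy-1-benzofuran-2-yl]benzene-1,3-diol; E alkene), via tetrahydroxy ketone 19 (not isolated)
Conditions: HCl (0.5 M in MeOH), 45 °C, N2, ca. 3 h, stopped at full conversion
Reagents that add atoms: none
Why: Acid-catalysed transacetalisation to methanol removes all four MOM groups, and the freed C2 phenol adds to the ketone to give a hemiketal whose dehydration (cyclodehydration of an o-hydroxybenzyl ketone) is driven by furan aromaticity, while dilute acid and mild heating keep the E-geranyl chain from closing to a chroman.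

**Compound list**
1 | 4-bromoresorcinol | Oc1ccc(Br)c(O)c1 | starting material
2 | 1-bromo-2,4-bis(methoxymethoxy)benzene | COCOc1ccc(Br)c(OCOC)c1 | intermediate
3 | ethylene oxide | C1CO1 | starting material
4 | [2,4-bis(methoxymethoxy)phenyl]lithium (not isolated) | [Li]c1ccc(OCOC)cc1OCOC | intermediate
5 | 2-[2,4-bis(methoxymethoxy)phenyl]ethan-1-ol | OCCc1ccc(OCOC)cc1OCOC | intermediate
6 | tert-butyl{2-[2,4-bis(methoxymethoxy)phenyl]ethoxy}dimethylsilane | CC(C)(C)[Si](C)(C)OCCc1ccc(OCOC)cc1OCOC | intermediate
7 | geranyl bromide, (2E)-1-bromo-3,7-dimethylocta-2,6-diene | CC(C)=CCC/C(C)=C/CBr | starting material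
8 | [3-(2-TBSO-ethyl)-2,6-bis(methoxymethoxy)phenyl]lithium (not isolated) | [Li]c1c(OCOC)ccc(CCO[Si](C)(C)C(C)(C)C)c1OCOC | intermediate
9 | tert-butyl{2-[3-geranyl-2,4-bis(methoxymethoxy)phenyl]ethoxy}dimethylsilane (E) | CC(C)=CCC/C(C)=C/Cc1c(OCOC)ccc(CCO[Si](C)(C)C(C)(C)C)c1OCOC | intermediate
10 | 2-[3-geranyl-2,4-bis(methoxymethoxy)phenyl]ethan-1-ol (E) | CC(C)=CCC/C(C)=C/Cc1c(OCOC)ccc(CCO)c1OCOC | intermediate
11 | [3-geranyl-2,4-bis(methoxymethoxy)phenyl]acetaldehyde (E, not isolated) | CC(C)=CCC/C(C)=C/Cc1c(OCOC)ccc(CC=O)c1OCOC | intermediate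
12 | [3-geranyl-2,4-bis(methoxymethoxy)phenyl]acetic acid (E) | CC(C)=CCC/C(C)=C/Cc1c(OCOC)ccc(CC(=O)O)c1OCOC | intermediate
13 | methyl [3-geranyl-2,4-bis(methoxymethoxy)phenyl]acetate (E) | CC(C)=CCC/C(C)=C/Cc1c(OCOC)ccc(CC(=O)OC)c1OCOC | intermediate
14 | methyl 3,5-dihydroxybenzoate | COC(=O)c1cc(O)cc(O)c1 | starting material
15 | methyl 3,5-bis(methoxymethoxy)benzoate | COC(=O)c1cc(OCOC)cc(OCOC)c1 | intermediate
16 | lithium enolate of 13 (not isolated) | CC(C)=CCC/C(C)=C/Cc1c(OCOC)ccc(C=C(OC)O[Li])c1OCOC | intermediate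
17 | methyl 3-[3,5-bis(methoxymethoxy)phenyl]-2-[3-geranyl-2,4-bis(methoxymethoxy)phenyl]-3-oxopropanoate (E alkene, racemic at C2) | CC(C)=CCC/C(C)=C/Cc1c(OCOC)ccc(C(C(=O)OC)C(=O)c2cc(OCOC)cc(OCOC)c2)c1OCOC | intermediate
18 | 1-[3,5-bis(methoxymethoxy)phenyl]-2-[3-geranyl-2,4-bis(methoxymethoxy)phenyl]ethan-1-one (E) | CC(C)=CCC/C(C)=C/Cc1c(OCOC)ccc(CC(=O)c2cc(OCOC)cc(OCOC)c2)c1OCOC | intermediate
19 | 1-(3,5-dihydroxyphenyl)-2-(3-geranyl-2,4-dihydroxyphenyl)ethan-1-one (E, not isolated) | CC(C)=CCC/C(C)=C/Cc1c(O)ccc(CC(=O)c2cc(O)cc(O)c2)c1O | intermediate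
20 | mulberrofuran L, 5-[7-geranyl-6-hydroxy-1-benzofuran-2-yl]benzene-1,3-diol (E) | CC(C)=CCC/C(C)=C/Cc1c(O)ccc2cc(-c3cc(O)cc(O)c3)oc12 | target

**Totals**
Total step count: 11.
Longest linear sequence: 10 steps (steps 1–7, then 9–11, from 4-bromoresorcinol). Step 8 is the one-step side branch.

**Three steps most likely to fail, with fallbacks**

Step 4 (allylation of aryllithium 8). The lithiation itself is secure. The alkylation, however, can give SN2′ product, Wurtz dimer of 7, or low conversion.
- The fallback sets out from 6 and comes back at 9, and it replaces the carbanion alkylation by a cross-coupling.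
- 6 is lithiated as before but quenched with I2 to give tert-butyl{2-[3-iodo-2,4-bis(methoxymethoxy)phenyl]ethoxy}dimethylsilane F1.
- Bromide 7 is treated with Bu3SnLi (THF, −78 °C) to give tributyl(geranyl)stannane F2.
- A Stille coupling of the two (Pd(PPh3)4 5 mol %, CuI 10 mol %, DMF, 80 °C) on zerovalent palladium joins the aryl carbon to the unsubstituted allyl terminus with the E geometry kept, giving 9.

Step 9 (crossed Claisen condensation). A methyl benzoate is only a moderate acceptor for an ortho-substituted arylacetate enolate, so conversion may stall.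
- The fallback sets out from 13 and 15 and comes back at 17, and it uses an aldehyde acceptor followed by oxidation.
- 15 is reduced with LiAlH4 (THF, 0 °C) to [3,5-bis(methoxymethoxy)phenyl]methanol F3.
- That alcohol is oxidised with MnO2 (CH2Cl2, rt) to 3,5-bis(methoxymethoxy)benzaldehyde F4.
- Enolate 16, made from 13 with 1.1 equiv LiN(SiMe3)2 at −78 °C, adds to this much more electrophilic carbonyl in an intermolecular aldol addition. This gives methyl 3-[3,5-bis(methoxymethoxy)phenyl]-2-[3-geranyl-2,4-bis(methoxymethoxy)phenyl]-3-hydroxypropanoate F5 as a mixture of racemic diastereomers, which does not matter.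
- NaHCO3-buffered Dess–Martin oxidation (CH2Cl2, rt) then gives 17.

Step 11 (acidic global deprotection and ring closure). Protonation of the C2″=C3″ alkene next to a free phenol can give a chroman before all four MOM groups are gone.
- The fallback sets out from 18 and comes back at 19 and then 20, and it swaps the acetals for silyl ethers so that no Brønsted acid strong enough to protonate the alkene is used.
- 18 is treated with Et3SiOTf and 2,2′-bipyridyl (CH2Cl2, 0 °C → rt), which turns aryl MOM ethers directly into aryl triethylsilyl ethers. This gives 1-[3,5-bis(triethylsilyloxy)phenyl]-2-[3-geranyl-2,4-bis(triethylsilyloxy)phenyl]ethan-1-one F6.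
- Bu4NF buffered with AcOH (THF, 0 °C) then releases 19. Any silyl enol ether formed on the way is cleaved in the same operation.
- 19 is closed to 20 with catalytic pyridinium p-toluenesulfonate in toluene at 80 °C over 4 Å molecular sieves.

**Further compounds**
F1 | step 4 | tert-butyl{2-[3-iodo-2,4-bis(methoxymethoxy)phenyl]ethoxy}dimethylsilane | CC(C)(C)[Si](C)(C)OCCc1ccc(OCOC)c(I)c1OCOC
F2 | step 4 | tributyl(geranyl)stannane, tributyl[(2E)-3,7-dimethylocta-2,6-dien-1-yl]stannane | CC(C)=CCC/C(C)=C/C[Sn](CCCC)(CCCC)CCCC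
F3 | step 9 | [3,5-bis(methoxymethoxy)phenyl]methanol | OCc1cc(OCOC)cc(OCOC)c1
F4 | step 9 | 3,5-bis(methoxymethoxy)benzaldehyde | O=Cc1cc(OCOC)cc(OCOC)c1
F5 | step 9 | methyl 3-[3,5-bis(methoxymethoxy)phenyl]-2-[3-geranyl-2,4-bis(methoxymethoxy)phenyl]-3-hydroxypropanoate (E alkene, mixture of racemic diastereomers) | CC(C)=CCC/C(C)=C/Cc1c(OCOC)ccc(C(C(=O)OC)C(O)c2cc(OCOC)cc(OCOC)c2)c1OCOC
F6 | step 11 | 1-[3,5-bis(triethylsilyloxy)phenyl]-2-[3-geranyl-2,4-bis(triethylsilyloxy)phenyl]ethan-1-one (E) | CC(C)=CCC/C(C)=C/Cc1c(O[Si](CC)(CC)CC)ccc(CC(=O)c2cc(O[Si](CC)(CC)CC)cc(O[Si](CC)(CC)CC)c2)c1O[Si](CC)(CC)CC
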